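**Plan**

Numbering: ring A is the propanoyl ring (C1 acyl, C3 bridge, C4 OMe, C5 H); ring B is the acetyl ring (C1' acyl, C3' bridge, C5' the CMe2 carbon).
Cuts: first both C5'–CH3 bonds, which turns ring B back into a 2,4,6-trihydroxyacetophenone ring. This works because ring B is an acylphloroglucinol dearomatised at one carbon only, C5', which lies between the enol carbons C4' and C6' and is the single unsubstituted carbon of the aromatic ring. Then the bridge bond CH2–C3', then the C3–CH2 bond of ring A and the O4–CH3 bond.
Forward: flopropione is methylated at O4 and aminomethylated at C3; the Mannich base releases an ortho-quinone methide that benzylates 2,4,6-trihydroxyacetophenone; the aromatic diarylmethane is then methylated twice at C5'. Both six-membered rings are bought and no ring is closed.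
Stereochemistry: the target has no stereocentre (C5' carries two identical methyl groups), so nothing has to be controlled.

Key step: step 4

Assumption: the enolised trione ring B is a set of rapidly interconverting tautomers, and the SMILES of the target stands for this mixture.

**Route**

Step 1
Reactants: 1 flopropione (2,4,6-trihydroxypropiophenone)
Product: 2 2,6-dihydroxy-4-methoxypropiophenone
Conditions: Me2SO4 (1.0 equiv), K2CO3 (1.0 equiv), acetone, reflux
Reagents that add atoms: dimethyl sulfate, COS(=O)(=O)OC
Why: Williamson ether synthesis in which the 4-OH, the only hydroxyl not hydrogen-bonded to the ketone and the most acidic one, should be methylated first, with one equivalent of reagent holding back the chelated 2- and 6-hydroxyls.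

Step 2
Reactants: 2 2,6-dihydroxy-4-methoxypropiophenone
Product: 3 1-[3-[(dimethylamino)methyl]-2,6-dihydroxy-4-methoxyphenyl]propan-1-one (Mannich base)
Conditions: 37% aq. HCHO (1.0 equiv), 40% aq. Me2NH (1.1 equiv), EtOH, 0 °C to rt
Reagents that add atoms: formaldehyde, C=O; dimethylamine, CNC
Why: phenolic Mannich reaction in which the iminium ion attacks one of the two equivalent electron-rich ring carbons (C3), and one equivalent of aldehyde together with separation of the zwitterionic mono-adduct from ethanol should limit the reaction to a single aminomethylation.

Step 3
Reactants: 3 Mannich base; 4 2,4,6-trihydroxyacetophenone (3 equiv)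
Product: 6 1-[3-[(3-acetyl-2,4,6-trihydroxyphenyl)methyl]-2,6-dihydroxy-4-methoxyphenyl]propan-1-one (aromatic methylene-bridged dimer), via ortho-quinone methide 5 (not isolated)
Conditions: 1,4-dioxane, 100 °C, N2 stream, slow addition of 3 to 4
Reagents that add atoms: none
Why: thermal elimination of dimethylamine from the phenolic Mannich base gives the ortho-quinone methide, which the phloroglucinol ring of 4 should capture at C3' by conjugate addition (Friedel–Crafts-type benzylation) and rearomatisation, the excess of 4 suppressing a second benzylation.

Step 4
Reactants: 6 aromatic methylene-bridged dimer; 7 iodomethane (two equivalents incorporated)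
Product: 9 2-acetyl-6-[(2,4-dihydroxy-6-methoxy-3-propanoylphenyl)methyl]-3,5-dihydroxy-4,4-dimethylcyclohexa-2,5-dien-1-one (the target CNP0241167.0), via monomethyl dimer 8 (not isolated)
Conditions: NaOMe (3.0 equiv), CH3I (2.2 equiv, added in portions), MeOH, 0 °C to rt, N2; then 1 M HCl, crystallisation
Reagents that add atoms: iodomethane (compound 7), CI
Why: Methoxide converts ring B, whose three free hydroxyls make it the most acidic part of 6, into a phloroglucinolate that reacts as a vinylogous enolate through C5' and displaces iodide from iodomethane (SN2) to give 8; 8 is deprotonated again and alkylated a second time at the same carbon, which becomes quaternary and fixes ring B as the enolised 2-acylcyclohexane-1,3,5-trione. The closest known reaction is the alkylative dearomatisation of acylphloroglucinols to acylfilicinic acids with CH3I and NaOMe in methanol. No ring is closed and no stereocentre arises, because C5' carries two identical methyl groups. The step needs C- over O-methylation, which hydrogen-bonding methanol and the soft iodide electrophile favour, and it needs site selectivity for C5' over the benzyl-bearing C3' and over C5–H of ring A. C5' is the only unsubstituted carbon of the more highly charged ring, C3' is screened by the di-ortho-substituted benzyl group, and ring A, with a 4-methoxy group and two ketone-chelated hydroxyls, should not reach a comparable charge density at this base stoichiometry. Low temperature and no more than three equivalents of base should keep the methylene bridge from retro-Michael scrambling, and the product leaves as a delocalised, weakly nucleophilic enolate that should resist a third methylation.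

**Compound list**

1 | flopropione (2,4,6-trihydroxypropiophenone) | CCC(=O)c1c(O)cc(O)cc1O | starting material
2 | 2,6-dihydroxy-4-methoxypropiophenone | CCC(=O)c1c(O)cc(OC)cc1O | intermediate
3 | 1-[3-[(dimethylamino)methyl]-2,6-dihydroxy-4-methoxyphenyl]propan-1-one (Mannich base) | CCC(=O)c1c(O)cc(OC)c(CN(C)C)c1O | intermediate
4 | 2,4,6-trihydroxyacetophenone | CC(=O)c1c(O)cc(O)cc1O | starting material
5 | 3-hydroxy-5-methoxy-6-methylidene-2-propanoylcyclohexa-2,4-dien-1-one (ortho-quinone methide of ring A) | CCC(=O)C1=C(O)C=C(OC)C(=C)C1=O | intermediate
6 | 1-[3-[(3-acetyl-2,4,6-trihydroxyphenyl)methyl]-2,6-dihydroxy-4-methoxyphenyl]propan-1-one (aromatic methylene-bridged dimer) | CCC(=O)c1c(O)cc(OC)c(Cc2c(O)cc(O)c(C(C)=O)c2O)c1O | intermediate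
7 | iodomethane | CI | starting material
8 | 1-[3-[(3-acetyl-2,4,6-trihydroxy-5-methylphenyl)methyl]-2,6-dihydroxy-4-methoxyphenyl]propan-1-one (monomethyl dimer) | CCC(=O)c1c(O)cc(OC)c(Cc2c(O)c(C)c(O)c(C(C)=O)c2O)c1O | intermediate
9 | 2-acetyl-6-[(2,4-dihydroxy-6-methoxy-3-propanoylphenyl)methyl]-3,5-dihydroxy-4,4-dimethylcyclohexa-2,5-dien-1-one (CNP0241167.0) | CCC(=O)c1c(O)cc(OC)c(CC2=C(O)C(C)(C)C(O)=C(C(C)=O)C2=O)c1O | target

**Step count and risks**

Total step count: 4. Longest linear sequence: 4 steps (1 → 2 → 3 → 6 → 9).

Steps most likely to fail:

1. Step 4. What may go wrong: methylation spreading to the benzyl-bearing C3', to C5 of ring A or to oxygen, a third methylation of ring B, and base-induced retro-Michael opening of the bridge with scrambling to symmetrical dimers. Fallback: install the gem-dimethyl group before the bridge. Setting out from 4, C,C-dimethylation with iodomethane 7 and NaOMe in methanol should give acetylfilicinic acid F1. Its only ring C–H carbon then captures the quinone methide 5 released from Mannich base 3 in 1,4-dioxane at 100 °C. This comes back to the route at the target 9.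

2. Step 3. What may go wrong: addition of the quinone methide to its own precursor or to product 6 (oligomers, double benzylation of 4), and amine-mediated transfer of the methylene unit leading to symmetrical dimers. Fallback: replace the thermally generated quinone methide by a stable benzylic acetate that is ionised by a Lewis acid. Setting out from 3, heating in acetic anhydride should exchange the dimethylamino group for acetate and acetylate both phenols, giving (2,4-diacetoxy-6-methoxy-3-propanoylphenyl)methyl acetate F2. F2 should benzylate an excess of 4 with BF3·OEt2 in 1,4-dioxane at rt (Friedel–Crafts benzylation; the acetylated ring A cannot add to its own cation) to give the ring A di-O-acetyl dimer F3. K2CO3 in methanol at 0 °C then removes the two aryl acetates and comes back to the route at 6.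

3. Step 2. What may go wrong: double aminomethylation at C3 and C5, and premature loss of dimethylamine from 3 followed by self-condensation to the symmetrical ring A dimer. Fallback: bring in the carbon at the aldehyde oxidation level, where the first substitution deactivates the ring toward a second. Setting out from 2, Vilsmeier–Haack formylation (POCl3, DMF, then aqueous hydrolysis) should give 2,4-dihydroxy-6-methoxy-3-propanoylbenzaldehyde F4. Reductive amination with dimethylamine and NaBH(OAc)3 in 1,2-dichloroethane then comes back to the route at 3.

**Further compounds**

F1 | step 4 | acetylfilicinic acid (2-acetyl-3,5-dihydroxy-4,4-dimethylcyclohexa-2,5-dien-1-one) | CC(=O)C1=C(O)C(C)(C)C(O)=CC1=O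
F2 | step 3 | (2,4-diacetoxy-6-methoxy-3-propanoylphenyl)methyl acetate | CCC(=O)c1c(OC(C)=O)cc(OC)c(COC(C)=O)c1OC(C)=O
F3 | step 3 | 4-[(3-acetyl-2,4,6-trihydroxyphenyl)methyl]-5-methoxy-2-propanoyl-1,3-phenylene diacetate | CCC(=O)c1c(OC(C)=O)cc(OC)c(Cc2c(O)cc(O)c(C(C)=O)c2O)c1OC(C)=O
F4 | step 2 | 2,4-dihydroxy-6-methoxy-3-propanoylbenzaldehyde | CCC(=O)c1c(O)cc(OC)c(C=O)c1O
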